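The north run levelled off at 95.3% of the Q charged and the west run at 96.3%, averaging the readings after the first. Q read 0.4% and 0% at their last points, so a few per cent had gone somewhere other than Z.

| flask | Q | D | temperature | remark | time |
|---|---|---|---|---|---|
| north | 0.020 M | 2.5 mol% | 15 °C | run made earlier |  |
| west | 0.020 M | 10 mol% | 35 °C | run made earlier |  |
| gamma | 0.020 M | 5 mol% | 50 °C |  | 6.0 h |
| zeta | 0.020 M | 5 mol% | 20 °C |  | 6.0 h |
| alpha | 0.020 M | 5 mol% | 35 °C |  | 6.0 h |

| run | time / h | Z / % | Q / % |
|---|---|---|---|
| north | 4.00 | 93.0 | 0 |
| north | 8.00 | 95.7 | 0.2 |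
| north | 12.0 | 94.7 | 0 |
| north | 15.0 | 95.5 | 0 |
| north | 25.0 | 95.4 | 0.4 |
| west | 0.500 | 90.6 | 0 |
| west | 1.00 | 96.6 | 0.2 |
| west | 2.00 | 96.2 | 0.2 |
| west | 4.00 | 96.1 | 0.5 |
| west | 8.00 | 96.3 | 0 |

(readings scatter by 0.3 percentage points)

- as a solid, counted per litre of solution: Q
- at the start none of Q is in solution
- what has only dissolved of Q counts as not reacted

* the flask with the highest amount of Z, in percent of the Q charged ("all alike" if they lie within 1.5 percentage points) (gamma / zeta / alpha / all alike)
* final Z, as a percentage of the Q charged, in gamma
* final Z, as a percentage of the Q charged, in zeta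
* final Z, as a percentage of the Q charged, in alpha

I first worked with the fraction still to rise, taking the rise as a single exponential, which was my assumption. West at 0.500 h lacked 5.92% of its level, which gives a time constant of 0.177 h. North at 4.00 h lacked 2.44%, which gives 1.08 h. North has no reading before 4.00 h, so its start and its bend went unseen, and its constant is an estimate from one reading. Even so, north's constant, the longer of the two, fits 5.56 times into the 6.0 h asked, so I expected flat curves in gamma, zeta and alpha, and the question became the height of the level.

For that I defined the loss ratio ρ, the charged Q that did not become Z per Z made, the inverse of a selectivity factor. It read 0.0490 in north and 0.0384 in west, but those runs differ in both loading and temperature. I assumed that Z forms through D and the loss does not, so that ρ falls in proportion to loading. Brought to 5 mol%, north becomes 0.0245 at 15 °C and west 0.0768 at 35 °C. The remaining gap gives 12.1 K, the doubling step, the temperature rise that doubles ρ at fixed loading. This is a reading from two runs plus my assumption. With Z as the charge divided by one plus ρ, I reckoned 96.8% in zeta, 92.9% in alpha and 84.7% in gamma, so zeta came highest.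

The forecast gave 96.2% in gamma, 95.7% in zeta and 96% in alpha, and so all alike: “The flasks should lie within 1.5 points.” My reckoning differs from it in gamma, in alpha and in the choice of the highest flask.

The flasks gave 86.0% in gamma, 96.9% in zeta and 93.4% in alpha, so the answer is zeta.

    G + D → D + Z (k = 4.24 /M/s, Ea = 60.0 kJ/mol)
    Q ⇌ G, rate k2*(cs2 - [G]) while solid is left; crystals form when [G] > cs2 (solubility = 5.30 mM, k = 0.00318 /s)
    G → X (k = 2.42 × 10⁻⁴ /s, Ea = 96.0 kJ/mol)
    2 D → E (k = 0.0953 /M/s, Ea = 61.0 kJ/mol)
    (constants at 35 °C)

Gamma's shortfall is the loss of G to X: with that step taken away, Z in gamma goes from 86.0% to 100%. Gamma's ρ of 0.162 against zeta's 0.0317 gives a doubling step of 12.7 K, beside my 12.1 K. Carried to the neighbour, zeta's recipe at 45 °C, my 12.1 K put ρ at 0.136 and Z at 88.0%; that flask gave 89.1%.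

The readings were computed with made-up constants; scatter was added.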